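Readings and results come from a simulation on assumed constants; scatter was added.

- Late in the delta flask, count what is left, not what was made: target still to come is reckoned as a constant times the exposure, which is the logarithmic mean of the substrate fractions at the two ends of an interval, times its length.

| flask | substrate | gas phase | remark | time |
|---|---|---|---|---|
| delta | 0.050 M | 8.8 mM (held) | the very flask that is asked about, followed so far |  |
| gamma | 0.075 M | 8.8 mM (held) | run made earlier |  |
| flask | 0.050 M | 8.8 mM (held) |  | 30 min |

| run | time / min | target / % | substrate / % |
|---|---|---|---|
| delta | 1.50 | 1.7 | 77.9 |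
| delta | 3.00 | 2.7 | 62.8 |
| delta | 5.00 | 4.4 | 49.0 |
| delta | 6.00 | 6.4 | 44.2 |
| delta | 8.00 | 8.5 | 35.8 |
| delta | 10.0 | 10.1 | 29.7 |
| delta | 12.0 | 11.2 | 25.1 |
| gamma | 3.00 | 2.7 | 53.4 |
| gamma | 6.00 | 4.7 | 35.2 |
| gamma | 10.0 | 7.9 | 23.0 |
| gamma | 12.0 | 9.0 | 19.6 |
| gamma | 15.0 | 10.0 | 15.2 |
| gamma | 20.0 | 12.7 | 10.9 |

(readings scatter by 0.3 percentage points)

- how much target there is at 30 min, in percent of the substrate charged
- the change that raises the amount of target at 30 min, in percent of the substrate charged most ("none" if none brings more than 2 percentage points) (larch / oak / none)
- amount of target at 30 min, in percent of the substrate charged, after larch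

- larch: doubling the transfer coefficient of the gas phase, all else as stated
- oak: doubling the saturation concentration of gas phase, all else as stated

- at the start none of the gas phase is in solution

- From 10.0 min to 20.0 min, the gamma run reads 0.0296 /min for the late target constant, the target made per minute per unit fraction of substrate left; it is a pseudo-first-order constant.
- Over the first 3.00 min of the delta run, the same reading is lower, 0.0113 /min, so I tie the constant to [dissolved gas], which starts from nothing.
- In the delta run, the inverse substrate fraction climbs 0.287 /min. Carried on, that leaves about 10.9% of the substrate at 30 min, an exposure of 3.07 min after 12.0 min, and 9.1 percentage points more target. My figure is 20.3%.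
- Turn the question round: for "none", the doubling of the constant that I expect from oak must add under 2 points, so the exposure must be below 0.675 min. After 12.0 min you have 4.55 times that. For oak to lose this margin, a run must show the constant not following the saturation concentration.
- The forecast gives 19.2%, oak as best and 22% after larch, holding that “Oak doubles the gas concentration”; my figure is higher than its 19.2%.
- The flask gives 19.7%. Best is oak, adding 13 points, while larch adds 5.5 points and reaches 25.1%.

    dissolved gas → decomposed reagent (k = 0.00220 /s)
    substrate → side product (k = 9.00 × 10⁻⁵ /s)
    2 substrate → self-condensation product (k = 0.0290 /M/s)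
    gas phase ⇌ dissolved gas, rate k4*(csat - [dissolved gas]) (kL = 0.00490 /s)
    substrate + dissolved gas → target (k = 0.0930 /M/s)

- In this flask, substrate falls from 25.6% at 12.0 min to 8.41% at 30.0 min, an exposure of 2.78 min. With 0.0296 /min, that makes 8.2 points of target, against 8.1 points simulated. The neighbouring flask runs on to 80 min, with substrate down to 0.924%, an exposure of 1.70 min beyond 30 min. So you reckon 5 points more, or 24.7% in all. That neighbouring flask holds 25.0% of target.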